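**Retrosynthetic overview**
1. Target 18 comes from triacetate 17 by ester cleavage. The furan ring of the benzofuran is closed last, by an intramolecular Perkin-type aldol condensation/decarboxylation of the 2-aryl-2-(2-formylphenoxy)acetic acid 16.
2. Acid 16 comes from ether 15 (Williamson union of salicylaldehyde 7 with α-bromo ester 14) by a LiOH step that saponifies, desilylates and lets the freed phenoxide open the (S)-epoxide 5-exo with inversion, giving the (R)-dihydrofuran.
3. Fragment 7 comes from resorcinol by two directed ortho-metalations (C2 geranylation, then C4 formylation).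
4. Fragment 14 comes from methyl 3,5-dihydroxyphenylacetate by iodination, Stille prenylation, Shi epoxidation and α-bromination.
5. Ring order: both benzene rings are bought; the dihydrofuran forms in step 12 and the benzofuran furan ring in step 13.

Assumption: the L-fructose-derived (ent-)Shi ketone is taken as an available catalyst, and the α-carbon of 14–16 is carried as a ~1:1 epimer mixture because it becomes sp2 (C2 of the benzofuran).

---

**Fragment A**

**Step 1**
Reactants: 1 resorcinol
Product: 2 1,3-bis(methoxymethoxy)benzene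
Conditions: MOMCl, i-Pr2NEt, CH2Cl2, 0 °C → rt
Reagents that add atoms: chloromethyl methyl ether, COCCl
Why: Double O-alkylation of the phenols installs two MOM ethers that later serve as ortho-directing groups.

**Step 2**
Reactants: 2; 3 geranyl bromide [(2E)-1-bromo-3,7-dimethylocta-2,6-diene]
Product: 4 2-[(2E)-3,7-dimethylocta-2,6-dien-1-yl]-1,3-bis(methoxymethoxy)benzene
Conditions: n-BuLi, THF, 0 °C; CuI, −78 °C; then 3, −78 °C → rt
Reagents that add atoms: geranyl bromide (3), CC(C)=CCC/C(C)=C/CBr
Why: Directed ortho-metalation occurs at C2 between the two OMOM groups, and the aryl copper species alkylates the allylic bromide SN2 with retention of the E-olefin.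

**Step 3**
Reactants: 4
Product: 5 3-[(2E)-geranyl]-2,4-bis(methoxymethoxy)benzaldehyde
Conditions: n-BuLi, TMEDA, THF, −20 → 0 °C; then DMF, → rt
Reagents that add atoms: N,N-dimethylformamide, CN(C)C=O
Why: A second MOM-directed ortho-lithiation at the only remaining ortho position, followed by DMF quench, gives the aldehyde with the required 1,2,3,4-substitution pattern.

**Step 4**
Reactants: 5
Product: 6 3-[(2E)-geranyl]-2,4-dihydroxybenzaldehyde
Conditions: HCl (≈1 M in MeOH), rt → 40 °C; NaHCO3 work-up
Reagents that add atoms: none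
Why: Acetal solvolysis removes both MOM groups under dilute acid at low temperature, conditions under which a trisubstituted olefin does not cyclise onto the phenol.

**Step 5**
Reactants: 6
Product: 7 4-(tert-butyldimethylsilyloxy)-3-[(2E)-geranyl]-2-hydroxybenzaldehyde
Conditions: TBSCl (1.05 equiv), imidazole, CH2Cl2, 0 °C
Reagents that add atoms: tert-butyldimethylsilyl chloride, CC(C)(C)[Si](C)(C)Cl
Why: The 2-OH is deactivated by its hydrogen bond to the aldehyde, so silylation is selective for the 4-OH.

**Fragment B**

**Step 6**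
Reactants: 8 methyl 2-(3,5-dihydroxyphenyl)acetate
Product: 9 methyl 2-[3,5-bis(tert-butyldimethylsilyloxy)phenyl]acetate
Conditions: TBSCl (2.4 equiv), imidazole, DMF, rt
Reagents that add atoms: tert-butyldimethylsilyl chloride, CC(C)(C)[Si](C)(C)Cl
Why: Routine phenol silylation masks both phenols so that no nucleophilic oxygen is present during epoxidation, enolate chemistry and coupling.

**Step 7**
Reactants: 9
Product: 10 methyl 2-[2-iodo-3,5-bis(tert-butyldimethylsilyloxy)phenyl]acetate
Conditions: NIS (1.05 equiv), MeCN, 0 °C → rt, dark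
Reagents that add atoms: N-iodosuccinimide, O=C1CCC(=O)N1I
Why: Electrophilic aromatic iodination goes to C2 (ortho/para to the two silyloxy groups) rather than the more hindered C4 between them, as for 3,5-dialkoxybenzyl systems.

**Step 8**
Reactants: 10; 11 tributyl(3-methylbut-2-en-1-yl)stannane
Product: 12 methyl 2-[3,5-bis(tert-butyldimethylsilyloxy)-2-(3-methylbut-2-en-1-yl)phenyl]acetate
Conditions: Pd(PPh3)4 (5 mol%), CuI (10 mol%), DMF, 80 °C
Reagents that add atoms: prenyltributylstannane (11), CCCC[Sn](CCCC)(CCCC)CC=C(C)C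
Why: Stille coupling under neutral conditions (compatible with aryl silyl ethers and the enolisable ester) delivers the linear prenyl arene by reductive elimination at the less hindered allyl terminus.

**Step 9**
Reactants: 12
Product: 13 methyl 2-[3,5-bis(tert-butyldimethylsilyloxy)-2-{[(2S)-3,3-dimethyloxiran-2-yl]methyl}phenyl]acetate
Conditions: ent-Shi ketone (L-fructose-derived, 30 mol%), Oxone, K2CO3, Bu4NHSO4, MeCN/DMM/aq. borate buffer (pH 10.5), 0 °C
Reagents that add atoms: Oxone (potassium peroxymonosulfate), OOS(=O)(=O)[O-].[K+]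
Why: Shi asymmetric epoxidation of the only olefin sets the stereocentre through the spiro transition state; the D-fructose catalyst gives the (R)-epoxide from R–CH2–CH=CMe2, so the enantiomeric catalyst gives the required (S)-epoxide.

**Step 10**
Reactants: 13
Product: 14 methyl 2-bromo-2-[3,5-bis(tert-butyldimethylsilyloxy)-2-{[(2S)-3,3-dimethyloxiran-2-yl]methyl}phenyl]acetate (≈1:1 epimers at C–Br)
Conditions: LiHMDS, TMSCl (in situ quench), THF, −78 °C; then NBS, −78 → −20 °C
Reagents that add atoms: N-bromosuccinimide, O=C1CCC(=O)N1Br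
Why: The ester enolate is trapped at once as the silyl ketene acetal (so it cannot attack the epoxide) and then brominated at the α-carbon by NBS, leaving the epoxide stereocentre untouched.

**Union and endgame**

**Step 11**
Reactants: 7; 14
Product: 15 methyl 2-[3,5-bis(tert-butyldimethylsilyloxy)-2-{[(2S)-3,3-dimethyloxiran-2-yl]methyl}phenyl]-2-{3-(tert-butyldimethylsilyloxy)-6-formyl-2-[(2E)-geranyl]phenoxy}acetate (epimers at the α-carbon)
Conditions: K2CO3 (anhydrous), acetone, rt → 45 °C
Reagents that add atoms: none (both partners are numbered reactants)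
Why: Williamson etherification: the phenoxide of 7 displaces the activated benzylic α-bromo ester (no β-hydrogen, so no elimination), and anhydrous carbonate in acetone spares the aryl silyl ethers, the epoxide and the aldehyde.

**Step 12**
Reactants: 15
Product: 16 2-{6-formyl-2-[(2E)-geranyl]-3-hydroxyphenoxy}-2-[(2R)-6-hydroxy-2-(2-hydroxypropan-2-yl)-2,3-dihydro-1-benzofuran-4-yl]acetic acid (epimers at the α-carbon)
Conditions: LiOH·H2O (10 equiv), THF/MeOH/H2O, rt → 40 °C, Ar; then citric acid to pH 4
Reagents that add atoms: lithium hydroxide/water, [Li+].[OH-] (oxygen of the CO2H)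
Why: Hydroxide saponifies the ester and cleaves the three aryl TBS ethers, and the phenoxide ortho to the epoxide opens it 5-exo-tet at the secondary carbon with inversion, converting (S)-epoxide into the (R)-dihydrobenzofuran carbinol.

**Step 13 (key ring closure)**
Reactants: 16
Product: 17 (2R)-4-{6-acetoxy-7-[(2E)-geranyl]-1-benzofuran-2-yl}-2-(2-acetoxypropan-2-yl)-2,3-dihydro-1-benzofuran-6-yl acetate
Conditions: Ac2O, NaOAc, 125 °C; then DMAP (cat.), 60 °C
Reagents that add atoms: acetic anhydride, CC(=O)OC(C)=O
Why: Perkin-type intramolecular aldol condensation: the mixed-anhydride enolate adds to the ortho-formyl group to close the five-membered ring, and the β-acetoxy acid loses CO2 and acetate to aromatise to the 2-arylbenzofuran. The phenols and the tertiary alcohol are acetylated in the same pot (DMAP completes the tertiary acetate), and the stereocentre has no acidic hydrogen and is untouched.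

**Step 14**
Reactants: 17
Product: 18 mulberrofuran X
Conditions: LiAlH4, THF, 0 °C; Rochelle-salt work-up
Reagents that add atoms: none
Why: Reductive cleavage removes the two aryl acetates and the hindered tertiary acetate without acid, so the geranyl phenol and the tertiary alcohol survive and the (R)-centre is unchanged.

---

**Compound list**
1 | resorcinol | Oc1cccc(O)c1 | starting material
2 | 1,3-bis(methoxymethoxy)benzene | COCOc1cccc(OCOC)c1 | intermediate
3 | geranyl bromide | CC(C)=CCC/C(C)=C/CBr | starting material
4 | 2-geranyl-1,3-bis(methoxymethoxy)benzene | COCOc1cccc(OCOC)c1C/C=C(\C)CCC=C(C)C | intermediate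
5 | 3-geranyl-2,4-bis(methoxymethoxy)benzaldehyde | COCOc1ccc(C=O)c(OCOC)c1C/C=C(\C)CCC=C(C)C | intermediate
6 | 3-geranyl-2,4-dihydroxybenzaldehyde | O=Cc1ccc(O)c(C/C=C(\C)CCC=C(C)C)c1O | intermediate
7 | 4-(TBS-oxy)-3-geranyl-2-hydroxybenzaldehyde | O=Cc1ccc(O[Si](C)(C)C(C)(C)C)c(C/C=C(\C)CCC=C(C)C)c1O | intermediate
8 | methyl 2-(3,5-dihydroxyphenyl)acetate | COC(=O)Cc1cc(O)cc(O)c1 | starting material
9 | methyl 2-[3,5-bis(TBS-oxy)phenyl]acetate | COC(=O)Cc1cc(O[Si](C)(C)C(C)(C)C)cc(O[Si](C)(C)C(C)(C)C)c1 | intermediate
10 | methyl 2-[2-iodo-3,5-bis(TBS-oxy)phenyl]acetate | COC(=O)Cc1cc(O[Si](C)(C)C(C)(C)C)cc(O[Si](C)(C)C(C)(C)C)c1I | intermediate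
11 | tributyl(3-methylbut-2-en-1-yl)stannane | CCCC[Sn](CCCC)(CCCC)CC=C(C)C | starting material
12 | methyl 2-[3,5-bis(TBS-oxy)-2-prenylphenyl]acetate | COC(=O)Cc1cc(O[Si](C)(C)C(C)(C)C)cc(O[Si](C)(C)C(C)(C)C)c1CC=C(C)C | intermediate
13 | methyl 2-[3,5-bis(TBS-oxy)-2-{[(2S)-3,3-dimethyloxiran-2-yl]methyl}phenyl]acetate | COC(=O)Cc1cc(O[Si](C)(C)C(C)(C)C)cc(O[Si](C)(C)C(C)(C)C)c1C[C@@H]1OC1(C)C | intermediate
14 | α-bromo ester of 13 (epimers at C–Br) | COC(=O)C(Br)c1cc(O[Si](C)(C)C(C)(C)C)cc(O[Si](C)(C)C(C)(C)C)c1C[C@@H]1OC1(C)C | intermediate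
15 | α-aryloxy ester from 7 + 14 (epimers at α-C) | COC(=O)C(Oc1c(C=O)ccc(O[Si](C)(C)C(C)(C)C)c1C/C=C(\C)CCC=C(C)C)c1cc(O[Si](C)(C)C(C)(C)C)cc(O[Si](C)(C)C(C)(C)C)c1C[C@@H]1OC1(C)C | intermediate
16 | 2-(6-formyl-2-geranyl-3-hydroxyphenoxy)-2-[(2R)-6-hydroxy-2-(2-hydroxypropan-2-yl)-2,3-dihydrobenzofuran-4-yl]acetic acid (epimers at α-C) | OC(=O)C(Oc1c(C=O)ccc(O)c1C/C=C(\C)CCC=C(C)C)c1cc(O)cc2c1C[C@H](C(C)(C)O)O2 | intermediate
17 | mulberrofuran X triacetate | CC(C)=CCC/C(C)=C/Cc1c(OC(C)=O)ccc2cc(-c3cc(OC(C)=O)cc4c3C[C@H](C(C)(C)OC(C)=O)O4)oc12 | intermediate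
18 | mulberrofuran X | CC(C)=CCC/C(C)=C/Cc1c(O)ccc2cc(-c3cc(O)cc4c3C[C@H](C(C)(C)O)O4)oc12 | target

**Total step count:** 14
**Longest linear sequence:** 9 steps (steps 1–5 then 11–14, or equally steps 6–10 then 11–14)

**Three steps most likely to fail**
- **Step 8** (Stille prenylation of a di-ortho-substituted, electron-rich aryl iodide; slow coupling, α/γ isomers, protodeiodination). Fallback: reverse the polarity. Convert 10 to the aryl pinacol boronate (Miyaura borylation) and couple it with prenyl methyl carbonate through a π-allyl-palladium intermediate, which favours the linear prenyl arene.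
- **Step 11** (etherification of a hindered, hydrogen-bonded phenol with a secondary benzylic bromide while three aryl TBS ethers must survive carbonate). Fallback: replace the SN2 union by a Mitsunobu coupling. Hydroxylate the enolate of 13 (Davis oxaziridine) to the α-hydroxy ester and join it to 7 with PPh3/DIAD under neutral conditions.
- **Step 13** (hot Ac2O/NaOAc on a substrate carrying a geranyl chain and a tertiary alcohol). Fallback: run the intramolecular aldol at the ester stage on 15 with base (DBU or KOt-Bu, THF) to give the 3-hydroxy-2,3-dihydrobenzofuran-2-carboxylate. Then saponify/desilylate and aromatise by a mild decarboxylative dehydration (DMF dineopentyl acetal, ≤60 °C), followed by the usual final deprotection.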